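**Strategy.** The route rests on disconnecting the side chain between the benzylic methylene C1' (on ring carbon C3 of the 2-hydroxy-5-methoxy-1,4-benzoquinone ring) and the acetoxy-bearing stereocentre C2'. The key step exploits the C2'–O bond: tetradecyl N,N-diisopropylcarbamate is deprotonated enantioselectively next to oxygen to a chiral carbenoid that captures 2,3,5,6-tetramethoxybenzyl pinacol boronate. A 1,2-migration of the benzyl group from boron to carbon expels the carbamate, forges C1'–C2' and sets the (R) centre in one operation, and C–B oxidation returns the carbinol oxygen. The tetramethoxyarene is the masked quinone ring, unveiled after acetylation by oxidative demethylation and regioselective hydrolysis of the methoxy group flanking the side chain.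

Key step: step 3

Remark: the quinone carbonyl oxygens formed in step 5 and the hydroxyl oxygen formed in step 6 are taken to come from water, the methoxy oxygens leaving as methanol.

**Step 1**
Reactants: 1 1,2,4,5-tetramethoxybenzene; 2 2-(chloromethyl)-4,4,5,5-tetramethyl-1,3,2-dioxaborolane
Product: 5 4,4,5,5-tetramethyl-2-(2,3,5,6-tetramethoxybenzyl)-1,3,2-dioxaborolane, via 2,3,5,6-tetramethoxyphenyllithium 3 (not isolated), via chloromethyl borate complex 4 (not isolated)
Conditions: n-BuLi, THF, 0 °C; then 2, −78 °C → rt
Reagents that add atoms: none
Why: Directed ortho-lithiation of 1 between two methoxy groups gives 3, which adds to the boron of 2, and the borate 4 should undergo 1,2-aryl migration with loss of chloride on warming (Matteson homologation of a halomethylboronate).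

**Step 2**
Reactants: 6 tetradecan-1-ol
Product: 7 tetradecyl N,N-diisopropylcarbamate
Conditions: NaH, THF, 0 °C; then iPr2NCOCl, reflux
Reagents that add atoms: N,N-diisopropylcarbamoyl chloride CC(C)N(C(C)C)C(Cl)=O
Why: O-acylation of the sodium alkoxide by the carbamoyl chloride (carbamate formation) installs the group that directs the deprotonation next to oxygen and later serves as the leaving group.

**Step 3**
Reactants: 7 tetradecyl N,N-diisopropylcarbamate; 5 4,4,5,5-tetramethyl-2-(2,3,5,6-tetramethoxybenzyl)-1,3,2-dioxaborolane
Product: 11 (2R)-1-(2,3,5,6-tetramethoxyphenyl)pentadecan-2-ol, via lithiated carbamate 8 (not isolated), via boronate complex 9 (not isolated), via secondary boronic ester 10 (not isolated)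
Conditions: s-BuLi, (−)-sparteine, Et2O, −78 °C; then 5, −78 °C; MgBr2·OEt2, reflux; then aq NaOH, H2O2, THF, 0 °C → rt
Reagents that add atoms: hydrogen peroxide OO
Why: s-BuLi complexed by (−)-sparteine removes the pro-S proton next to the carbamate oxygen of 7 at −78 °C (Hoppe deprotonation) to give the configurationally stable carbenoid 8, which adds to the boron atom of 5 with retention to form the boronate complex 9. On warming in the presence of MgBr2·OEt2 the benzyl group migrates from boron to carbon anti to the departing carbamate (1,2-metallate rearrangement with inversion), which forms the bond between the benzylic methylene and the carbinol carbon and gives the (R)-boronic ester 10; alkaline H2O2 then replaces boron by hydroxyl with retention. The closest known reaction type is the lithiation–borylation–oxidation of primary alkyl carbamates with pinacol boronic esters, a reagent-controlled Matteson-type homologation. No ring is closed. The new stereocentre is controlled by the chiral diamine, which selects the enantiotopic proton, and the retention–inversion–retention sequence relays this choice to the (R) configuration. The step needs capture of 8 at boron faster than deprotonation of the benzylic C–H of 5 and migration of carbon rather than of a pinacol oxygen; the Lewis acidity of the primary boronic ester and the far higher migratory aptitude of the benzyl carbon should secure both.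

**Step 4**
Reactants: 11 (2R)-1-(2,3,5,6-tetramethoxyphenyl)pentadecan-2-ol
Product: 12 (2R)-1-(2,3,5,6-tetramethoxyphenyl)pentadecan-2-yl acetate
Conditions: Ac2O, pyridine, DMAP (cat.), CH2Cl2, rt
Reagents that add atoms: acetic anhydride CC(=O)OC(C)=O
Why: DMAP-catalysed acyl transfer to the secondary alcohol (Steglich-type acylation) occurs at oxygen and leaves the stereocentre untouched.

**Step 5**
Reactants: 12 (2R)-1-(2,3,5,6-tetramethoxyphenyl)pentadecan-2-yl acetate
Product: 13 3-[(2R)-2-acetoxypentadecyl]-2,5-dimethoxy-1,4-benzoquinone
Conditions: (NH4)2Ce(NO3)6, MeCN/H2O, 0 °C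
Reagents that add atoms: water O
Why: Oxidative demethylation of a para-dimethoxyarene by the tetravalent cerium salt should give the para-quinone, and either para pair of methoxy groups leads to the same quinone because the arene is symmetric about the axis through the side-chain carbon, while the acetate keeps the side-chain oxygen from fragmenting or cyclising.

**Step 6**
Reactants: 13 3-[(2R)-2-acetoxypentadecyl]-2,5-dimethoxy-1,4-benzoquinone
Product: 14 3-[(2R)-2-acetoxypentadecyl]-2-hydroxy-5-methoxy-1,4-benzoquinone
Conditions: 70% aq HClO4, AcOH, rt
Reagents that add atoms: water O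
Why: Acid-catalysed addition–elimination of water (vinylogous ester hydrolysis) should occur at ring carbon C2, whose methoxy group is twisted out of conjugation by the neighbouring side chain as is known for 3-alkyl-2,5-dimethoxy-1,4-benzoquinones, while acetic acid as solvent makes acyl exchange at the secondary acetate degenerate.

**Compound list**
1 | 1,2,4,5-tetramethoxybenzene | COc1cc(OC)c(OC)cc1OC | starting material
2 | 2-(chloromethyl)-4,4,5,5-tetramethyl-1,3,2-dioxaborolane | ClCB1OC(C)(C)C(C)(C)O1 | starting material
3 | 2,3,5,6-tetramethoxyphenyllithium | [Li]c1c(OC)c(OC)cc(OC)c1OC | intermediate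
4 | lithium (chloromethyl)(2,3,5,6-tetramethoxyphenyl) pinacol borate | [Li+].ClC[B-]1(c2c(OC)c(OC)cc(OC)c2OC)OC(C)(C)C(C)(C)O1 | intermediate
5 | 4,4,5,5-tetramethyl-2-(2,3,5,6-tetramethoxybenzyl)-1,3,2-dioxaborolane | CC1(C)OB(Cc2c(OC)c(OC)cc(OC)c2OC)OC1(C)C | intermediate
6 | tetradecan-1-ol | CCCCCCCCCCCCCCO | starting material
7 | tetradecyl N,N-diisopropylcarbamate | CCCCCCCCCCCCCCOC(=O)N(C(C)C)C(C)C | intermediate
8 | (1S)-1-lithiotetradecyl N,N-diisopropylcarbamate, formed as its (−)-sparteine complex (ligand not drawn) | CCCCCCCCCCCCC[C@H]([Li])OC(=O)N(C(C)C)C(C)C | intermediate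
9 | lithium [(1S)-1-(N,N-diisopropylcarbamoyloxy)tetradecyl](2,3,5,6-tetramethoxybenzyl) pinacol borate | [Li+].CCCCCCCCCCCCC[C@H]([B-]1(Cc2c(OC)c(OC)cc(OC)c2OC)OC(C)(C)C(C)(C)O1)OC(=O)N(C(C)C)C(C)C | intermediate
10 | 2-[(2R)-1-(2,3,5,6-tetramethoxyphenyl)pentadecan-2-yl]-4,4,5,5-tetramethyl-1,3,2-dioxaborolane | CCCCCCCCCCCCC[C@H](Cc1c(OC)c(OC)cc(OC)c1OC)B1OC(C)(C)C(C)(C)O1 | intermediate
11 | (2R)-1-(2,3,5,6-tetramethoxyphenyl)pentadecan-2-ol | CCCCCCCCCCCCC[C@H](Cc1c(OC)c(OC)cc(OC)c1OC)O | intermediate
12 | (2R)-1-(2,3,5,6-tetramethoxyphenyl)pentadecan-2-yl acetate | CCCCCCCCCCCCC[C@H](Cc1c(OC)c(OC)cc(OC)c1OC)OC(C)=O | intermediate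
13 | 3-[(2R)-2-acetoxypentadecyl]-2,5-dimethoxy-1,4-benzoquinone | CCCCCCCCCCCCC[C@H](CC1=C(OC)C(=O)C=C(OC)C1=O)OC(C)=O | intermediate
14 | 3-[(2R)-2-acetoxypentadecyl]-2-hydroxy-5-methoxy-1,4-benzoquinone (CNP0332196.1) | CCCCCCCCCCCCC[C@H](CC1=C(O)C(=O)C=C(OC)C1=O)OC(C)=O | target

**Total step count:** 6
**Longest linear sequence:** 5 steps (step 1 or step 2, then steps 3 to 6)

**Steps most likely to fail**

1. Step 6. The strong acid may cleave the side-chain acetate, after which the freed hydroxyl could cyclise onto ring carbon C2, or water may attack the wrong methoxy-bearing carbon or both. Fallback: set out from acetate 12 and differentiate the oxygens before the ring is oxidised. BCl3 (CH2Cl2, −78 → 0 °C) should cleave the two methoxy groups that flank the side chain, these being the most hindered and most Lewis basic, to give (2R)-1-(2,6-dihydroxy-3,5-dimethoxyphenyl)pentadecan-2-yl acetate F1. Oxidation of F1 with PhI(OAc)2 in MeCN/H2O at 0 °C should convert one para-methoxyphenol unit into the quinone with loss of methanol, the second phenol remaining as the quinone hydroxyl. Both para pairs are equivalent by symmetry, so the regiochemistry is fixed, and the sequence comes back to the route at target 14 without passing through 13.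

2. Step 3. Borate formation with the di-ortho-substituted benzyl boronate may be slow or reversible, the 1,2-migration may stay incomplete, or the lithiated carbamate may lose configurational integrity if it warms. Fallback: set out from arene 1 and take the stereocentre from the chiral pool. Dodecylmagnesium bromide with CuI (cat.) in THF at −40 °C should open (R)-epichlorohydrin at the terminal ring carbon to give (2R)-1-chloropentadecan-2-ol F2, and NaOH should close it to (2R)-2-tridecyloxirane F3. Aryllithium 3, generated from 1 as in step 1, should then open F3 at its terminal carbon in the presence of BF3·OEt2 (THF, −78 °C), with the configuration at the carbinol carbon untouched. This comes back to the route at alcohol 11.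

3. Step 1. The hindered aryllithium may add poorly to boron, or the borate may fail to rearrange and return 1 on work-up. Fallback: set out from arene 1 and build the benzylic carbon at the aldehyde oxidation level. Quenching aryllithium 3 with DMF should give 2,3,5,6-tetramethoxybenzaldehyde F4, NaBH4 in MeOH should reduce it to (2,3,5,6-tetramethoxyphenyl)methanol F5, and PBr3 in Et2O at 0 °C should give 3-(bromomethyl)-1,2,4,5-tetramethoxybenzene F6, used crude. Borylation of F6 with B2pin2, Pd(dba)2, tris(4-methoxyphenyl)phosphine and KOAc in toluene at 50 °C comes back to the route at boronic ester 5.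

**Further compounds**
F1 | step 6 | (2R)-1-(2,6-dihydroxy-3,5-dimethoxyphenyl)pentadecan-2-yl acetate | CCCCCCCCCCCCC[C@H](Cc1c(O)c(OC)cc(OC)c1O)OC(C)=O
F2 | step 3 | (2R)-1-chloropentadecan-2-ol | CCCCCCCCCCCCC[C@@H](O)CCl
F3 | step 3 | (2R)-2-tridecyloxirane | CCCCCCCCCCCCC[C@@H]1CO1
F4 | step 1 | 2,3,5,6-tetramethoxybenzaldehyde | O=Cc1c(OC)c(OC)cc(OC)c1OC
F5 | step 1 | (2,3,5,6-tetramethoxyphenyl)methanol | OCc1c(OC)c(OC)cc(OC)c1OC
F6 | step 1 | 3-(bromomethyl)-1,2,4,5-tetramethoxybenzene | BrCc1c(OC)c(OC)cc(OC)c1OC
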